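The runs are calculated with constants of no real substance, noise included.

Count what each flask has made of its substrate before asking how fast it went.

| flask | substrate | remark | time |
|---|---|---|---|
| south-west | 0.032 M | run made earlier |  |
| west | 0.37 M | run made earlier |  |
| Monday's | 0.025 M |  | 30 min |
| Saturday's | 0.060 M |  | 30 min |
| Thursday's | 0.20 M |  | 30 min |
| Wednesday's | 0.050 M |  | 30 min |
| Tuesday's | 0.30 M |  | 30 min |
| Sunday's | 0.10 M |  | 30 min |

- south-west (time / min: target / %, substrate / %): 4.00: 66.0, 4.2; 8.00: 70.2, 1.7; 12.0: 70.4, 0; 15.0: 72.1, 0.1; 20.0: 69.6, 0
- west (time / min: target / %, substrate / %): 2.00: 13.7, 9.5; 5.00: 19.8, 2.0; 10.0: 21.8, 1.9; 15.0: 19.8, 0; 20.0: 21.1, 0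

(scatter of a reading: 1 percentage point)

* the flasks by amount of target, in percent of the substrate charged, highest first, at 30 min (Monday's / Saturday's / Thursday's / Wednesday's / Tuesday's / Sunday's)
* the amount of target, in percent of the substrate charged of the flask you put first, at 30 min
* the amount of target, in percent of the substrate charged of the flask you put last, at 30 min



The substrate stands at 0% by 12.0 min in the south-west run and at 0% by 15.0 min in the west run, both earlier than the asked time, and the target then stays flat within the scatter. So I set time aside and keep two amounts, the target and the rest of the charge. Their ratio, rest over target, is the loss odds L, the inverse of the overall selectivity. Averaging the last 4 readings of each run, I read 70.6% target in the south-west run and 20.6% in the west run: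

L, south-west = 0.417; L, west = 3.85

n = ln(ratio of the L) / ln(ratio of the charges) = 0.908

c(even) = 0.0839 M

I carry c(even), the even-odds concentration, the substrate charge at which this line gives as much target as rest, with L = (c(substrate)/c(even))^n and target = 1/(1+L). Since L rises from the south-west run to the west run, I order the flasks from the lowest charge upward, and I reckon 75.0% for Monday's and 23.9% for Tuesday's.

The forecast has my order, Monday's > Wednesday's > Saturday's > Sunday's > Thursday's > Tuesday's, but its own figures, 74% and 25%, on this ground: “Yield therefore falls steadily with concentration”.

The flasks give Monday's > Wednesday's > Saturday's > Sunday's > Thursday's > Tuesday's, with 75.2% in Monday's and 24.8% in Tuesday's.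

    substrate + intermediate → side product (k = 0.820 M⁻¹ s⁻¹)
    substrate → intermediate (k = 0.0117 s⁻¹)
    intermediate → target (k = 0.0466 s⁻¹)

Monday's ends with 24.8% side product, so its L is 0.330. The neighbour of Monday's, charged with 0.010 M of substrate and otherwise held as Monday's, stands at 0.119 of c(even), which gives L = 0.145 and 87.3% target. That neighbour holds 88.0% target and 12.0% side product at 30.0 min.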